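An easy step first: a racemate has zero excess, so the excess of right-handed substrate over left-handed substrate, their difference over their sum, measures how far the partner's hand has pulled the pair off zero. The racemization catalyst pulls it back. This is a kinetic resolution with a brake.

| setting | alder | maple | ochre | green |
|---|---|---|---|---|
| left-handed substrate | 10 mM | 10 mM | 10 mM | 10 mM |
| right-handed substrate | 10 mM | 10 mM | 10 mM | 10 mM |
| partner | 27 mM | 60 mM | 30.0 mM | 120 mM |
| racemization catalyst | 5 µM | 5 µM | 5.0 µM | 5.0 µM |
| impurity | 2.7 µM | 2.7 µM | 2.7 µM | 2.7 µM |
| remark | run made earlier | run made earlier |  |  |
| time |  |  | 6.0 h | 6.0 h |

| run | time / h | right-handed substrate / % | left-handed substrate / % |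
|---|---|---|---|
| alder | 0.250 | 49.4 | 47.8 |
| alder | 0.500 | 48.7 | 47.7 |
| alder | 1.33 | 46.4 | 46.1 |
| alder | 3.00 | 43.5 | 42.1 |
| maple | 0.250 | 48.5 | 47.6 |
| maple | 0.500 | 47.5 | 45.9 |
| maple | 1.33 | 42.4 | 40.4 |
| maple | 3.00 | 36.0 | 33.5 |

(standard deviation of a reading: 0.5 percentage points)

- partner is single-handed; left-handed substrate and right-handed substrate are mirror images of each other, charged as a racemate, each of them at the stated concentration
- what was read earlier has a scatter of 0.5 percentage points, one standard deviation
- steps thought possible: partner + left-handed substrate -> left-handed product; partner + right-handed substrate -> right-handed product; left-handed substrate + racemization catalyst <-> right-handed substrate + racemization catalyst; partner -> decomposed reagent; racemization catalyst + impurity -> spent catalyst A; partner + racemization catalyst -> spent catalyst B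
- an excess is below zero if the other one leads
- the handed part of partner does not stay in what it makes, so the products of the two hands are mirror images too

1. which of the two ends with the higher excess of right-handed substrate over left-handed substrate among what is left of the two ("neither" if they lie within 2 percentage points) (ochre / green / neither)
2. excess of right-handed substrate over left-handed substrate among what is left of the two at the end, ochre
3. excess of right-handed substrate over left-handed substrate among what is left of the two at the end, green

Now the run in slow motion, as we reckon it. In the first instants we assume each impurity takes one catalyst into spent catalyst A, and that leaves 2.30 µM: we call this the working catalyst w, the catalyst charge minus the impurity charge. It is the same in alder, maple, ochre and green.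

In the middle, partner consumes both hands while w keeps mixing them, and in maple at 3.00 h the reading of left-handed substrate is lower than that of right-handed substrate. At 3.00 h the readings give an excess of 1.64% in alder and 3.60% in maple, each carrying the scatter of 0.5 percentage points per reading. Their ratio, 2.20, is itself a reading that carries this scatter; it lies near the partner ratio, 2.22, so at fixed w we scale the excess with partner.

Assuming that the excess at the end stands where it stood at 3.00 h, that gives 1.80% for ochre and 7.19% for green. Later, partner can also wear w down into spent catalyst B, and green is charged with more partner than ochre, so we take our green figure as low.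

The forecast says green, with 2.5% for ochre and 8% for green, both higher than our figures. Its ground: “Green clearly ends higher, though the catalyst lifetime is poorly defined.”

The flasks give green, with 1.19% for ochre and 9.33% for green, so the forecast stands. In green at 6.00 h, spent catalyst A holds 54.0% of the catalyst, and w leaves 46.0% for the rest: 18.4% still racemization catalyst and 27.6% spent catalyst B. For the forecast to go wrong, the recipe has to differ: with all else held, green's answer has moved by 5 points at 4.16 µM or 7.81 µM of catalyst, that is, at w of 1.46 µM or 5.11 µM.

    partner + left-handed substrate → left-handed product (k = 0.0559 M⁻¹ min⁻¹)
    partner + right-handed substrate → right-handed product (k = 0.0204 M⁻¹ min⁻¹)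
    left-handed substrate + racemization catalyst ⇌ right-handed substrate + racemization catalyst, rate k3*[racemization catalyst]*[left-handed substrate] forward; the back reaction follows from the equilibrium constant (k = 7830 M⁻¹ min⁻¹)
    partner → decomposed reagent (k = 6.39 × 10⁻⁴ min⁻¹)
    racemization catalyst + impurity → spent catalyst A (k = 55700 M⁻¹ min⁻¹)
    partner + racemization catalyst → spent catalyst B (k = 0.0252 M⁻¹ min⁻¹)

Now take ochre's neighbour with 1.20 µM of catalyst: w comes to −1.50 µM, below zero, so we expect no catalyst to remain and 55.6% of the impurity to stay. Computed, it holds 0% of its catalyst and 55.8% of its impurity, and its excess is 15.1%.

(Readings and results come from a simulation from invented constants; the scatter is artificial.)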